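Which flask still holds its product as target after 10 h, and by how much?

| flask | substrate | solid reagent | temperature | remark | time |
|---|---|---|---|---|---|
| epsilon | 31 mM | 70.5 mM | 55 °C | run made earlier |  |
| zeta | 70 mM | 70.5 mM | 80 °C | run made earlier |  |
| grey | 47 mM | 70.5 mM | 60 °C |  | 10 h |
| green | 47 mM | 70.5 mM | 80 °C |  | 10 h |
| amber | 47 mM | 70.5 mM |  | at 60 °C until 2.0 h, from then on at 100 °C | 10 h |
| ochre | 47 mM | 70.5 mM | 100 °C |  | 10 h |

- epsilon (time / h: target / %, isomer of the product / %): 1.33: 0, 0.3; 2.50: 0.2, 0.2; 4.00: 1.4, 0.6; 5.00: 3.2, 1.7; 6.00: 4.8, 2.0
- zeta (time / min: target / %, isomer of the product / %): 30.0: 0, 0.5; 60.0: 0.1, 0.6; 80.0: 1.0, 1.6; 120: 1.2, 3.4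

(readings scatter by 0.5 percentage points)

- as a solid, counted per litre of solution: solid reagent
- at the start none of the solid reagent is in solution

1. which flask leads in share of target in all that became target or isomer of the product ("all alike" within 1.5 percentage points) (grey / green / amber / ochre / all alike)
2. share of target in all that became target or isomer of the product, grey
3. share of target in all that became target or isomer of the product, green
4. share of target in all that became target or isomer of the product, amber
5. share of target in all that became target or isomer of the product, ochre

What I watch is whether target stops rising while isomer of the product keeps climbing. In zeta, target stands at 1.2% while isomer of the product gains 1.8 percentage points from 80.0 min to 120 min. That gives 0.444 h, the holding time: target at the end of a span, as a fraction of the charge, divided by the mean rate of isomer growth over that span. I assume both products share one feed, so the ratio sets aside the different substrate charges of the runs. Epsilon's readings from 4.00 h to 6.00 h give 6.86 h, with its target still climbing. Both carry the scatter of 0.5 points.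

A straight line of ln(holding time) against temperature gives my ladder, fastest first:

ochre, 100 °C: holding time 0.0498 h, run n = 201 holding times

green, 80 °C: holding time 0.444 h, run n = 22.5

grey, 60 °C: holding time 3.97 h, run n = 2.52

Epsilon's lag, as a reading, falls between the last two rungs: epsilon shows 0.2% target at 2.50 h, a time longer than zeta's holding time and shorter than my holding time for grey. With a steady feed, the share of target (the selectivity) follows:

share = (1 − exp(−n))/n

My shares are grey 36.5%, green 4.44% and ochre 0.498%. Amber spends 8.00 h at 100 °C, which gives 0.622%.

The forecast names grey as leader, with 62% for grey, 40% for green, 26% for amber and 23% for ochre, and it notes: “Target shows a lag, probably from the solid dissolving, while isomer does not”. My shares for green, amber and ochre stand below these.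

The flasks give 48.8% for grey, 2.48% for green, 0.281% for amber and 0.274% for ochre, so grey leads.

    substrate + partner → intermediate + released group (k = 0.00230 L mol⁻¹ s⁻¹, Ea = 56.0 kJ mol⁻¹)
    intermediate ⇌ target (K = 0.740, k = 0.00160 s⁻¹, Ea = 104 kJ mol⁻¹, ΔH = −59.0 kJ mol⁻¹)
    intermediate ⇌ isomer of the product (K = 220, k = 9.20 × 10⁻⁴ s⁻¹, Ea = 113 kJ mol⁻¹, ΔH = −30.0 kJ mol⁻¹)
    2 partner → homo dimer (k = 0.00570 L mol⁻¹ s⁻¹, Ea = 73.0 kJ mol⁻¹)
    solid reagent ⇌ partner, rate k5*(cs5 - [partner]) while solid is left; crystals form when [partner] > cs5 (solubility = 39.0 mM, k = 3.80 × 10⁻⁵ s⁻¹)
    (constants at 80 °C)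

In green, target goes from 1.10% at 5.00 h to 0.985% at 10.0 h while isomer of the product goes from 17.4% to 38.7%, so the holding time reads 0.231 h and the run lasts 43.3 holding times. In grey, target is still rising over the same span, from 3.96% to 9.66%, while isomer of the product goes from 2.80% to 10.1%, so the holding time reads 6.58 h, the run lasts 1.52 holding times, and the share of target stands at 48.8%.

Readings and results come from a simulation from invented constants, noise included.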